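**Remark on the chemistry (numbering used throughout):** ring A is numbered C1 (bearing C7, the CH2OH carbon), C2 (bearing the bridging carbon C8), C3 (OH), C4 (OH), C5 (Br), C6 (H); ring B carries primed numbers with C1' on C8. The target has no stereocentre, and the one centre created at C8 in step 6 is carried as the racemate and erased in step 8.

## Structural features

The target is a diarylmethane: two benzene rings joined through the methylene carbon C8, with no further ring and no stereocentre, so no stereochemical relationship has to be set. Ring A is pentasubstituted in an unbroken sequence, C1 (CH2OH), C2 (C8), C3 (OH), C4 (OH), C5 (Br), with only C6 free; ring B is a 3-bromo-4-hydroxyphenyl group. The fragile groups are the catechol at C3/C4 (air-sensitive once free), the benzylic alcohol at C7, which lies para to the C4 hydroxyl and can ionise to a quinone methide under acid, base or heat, and the two aryl bromides, which rule out catalytic hydrogenolysis, halogen–metal exchange and low-valent transition metals late in the route. The real difficulty is regiochemical: five different substituents must sit on adjacent carbons of ring A, bromine must end up at C5 and C3' and nowhere else, and three phenols must be released without loss of the C7 hydroxyl. The core of the problem is the pair of adjacent one-carbon substituents on C1 and C2 next to the C3 oxygen. Viewed from the C1–C2 bond this is the pattern left when a 3-alkoxyaryne takes a carbon nucleophile at C1 and a carbon electrophile at C2; the key step uses exactly this, an isocyanide carbon becoming C7 and an aldehyde carbon becoming C8.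

## Logic of the disconnections

20 to 19: no skeletal bond is cut; C7 is taken back from the alcohol to the carboxylic acid level. The benzylic alcohol para to the C4 hydroxyl would not survive Lewis-acid dealkylation, so it is unveiled last. The gain is an intermediate that tolerates strong Lewis acids. The demand is a hydride reagent that reduces a carboxyl group beside three phenols and two aryl bromides without over-reducing the new C7–O bond.

19 to 18: the two O–CH3 bonds at C3–O and C4'–O are cut. Methyl ethers keep the C3 oxygen and the ring B oxygen masked through all earlier steps. The forward step needs a boron Lewis acid strong enough for both ethers that leaves the aryl bromides and the diarylmethane alone.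

18 to 17: the C5–Br bond is cut. With C4–OH as the only free phenol, its single open ortho position is C5 (C3 and the para carbon C1 are substituted), while ring B is only a bromoanisole. This places the halogen late, so the aryne precursor needs no bromine, which would not survive the lithiation used to make it. The demand is clean monobromination of ring A with one equivalent of electrophile.

17 to 16: the O–isopropyl bond at C4 is cut. A secondary alkyl ether at C4 is the device that distinguishes this oxygen from the two methyl ethers. The forward step must cleave it selectively with a mild Lewis acid at low temperature.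

16 to 15: the C8–O bond of a lactone is restored. The lactone holds C7 at the carboxyl level and C8 at the carbinol level, exactly what the key step delivers. The forward reduction removes the only stereocentre and must proceed without metals that attack aryl bromides.

15 to 14: the C7=O group is exchanged for C7=N–tert-butyl. This is a simple hydrolysis in the forward sense and the only demand is mild aqueous acid.

14 to 10, 11 and 12: the bonds C1–C7 and C2–C8 and the ring C7–O bond are cut, which removes the whole temporary five-membered ring and both one-carbon substituents at once. Ring A is reduced to a 3,4-dialkoxyaryne, ring B is bought complete with its bromine in 12, and C7 comes from 11. The forward step demands that the nucleophile attack C1 and not C2, which the C3 methoxy group of 10 is there to enforce.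

10 to 8: the O–S bond of the triflate is cut and the carbamate restored. In the forward sense the secondary carbamate is cleaved under amine base and the phenoxide sulfonylated in the same flask, so the C–Si bond never meets acid or fluoride.

8 to 5: the C2–Si bond is cut. The carbamate at C1 and the methoxy group at C3 flank C2, so a directed lithiation should choose this position over C6. The demand is protection of the carbamate N–H in the flask and low temperature.

5 to 4: the carbamoyl C–O bond is cut, leaving a phenol.

4 to 2: the C1–O bond is cut and replaced by the C1–CHO bond. An oxidative aryl migration turns the aldehyde carbon into a leaving formate, which requires an electron-rich ring.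

2 to 1: the O–isopropyl bond is cut, leaving a cheap phenolic aldehyde whose oxygen pattern already matches C3 and C4.

## Other disconnections considered

Alternative 1: the cut goes through ring A at C4–C5 and C1–C2, dividing it into a C2–C3–C4 dinucleophile and a C5–C6–C1 dielectrophile. In the forward direction the bis(silyl enol ether) A2 of diketone A1 would condense with enone ester A3 under TiCl4 (conjugate addition with loss of ethanol, aldol closure, loss of water) to give benzoate A4.
- In its favour: ring A is built with C7 (ester), C8 (aroyl carbon), the C3 oxygen and the C4 oxygen all placed by the connectivity of acyclic pieces. It needs no aryne and no fluoride-labile precursor, a point on which it is better than the chosen plan. The two oxygens emerge differentiated (free OH at C3, benzyl ether at C4), which equals the chosen plan.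
- Against it: the free hydroxyl is on C3, which would steer an electrophile to C6 (para) and not to C5, so the protection pattern must be inverted, with hydrogenolysis of the benzyl ether before any bromine is present. C8 arrives as a diaryl ketone between two ortho substituents and must be deoxygenated. Ring B arrives without bromine, so two separate selective brominations are needed. The regiochemistry of the condensation depends on the terminal carbon of A2 choosing the enol ether carbon of A3 over its keto carbonyl.
- Comparison: both plans deliver C7 and C8 at raised oxidation levels and each relies on one polar control element, so they are equal on that point. The chosen plan needs one late bromination where this one needs two. On step count the alternative would need about twelve to thirteen steps and offers no saving.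

Alternative 2: the cut is made in ring B at C1'–C6' and C2'–C3', so that ring B is grown on a finished ring A. Aldehyde A5 and enone A6 would undergo amine-catalysed Michael addition and aldol condensation to cyclohexenone A7, which is later dehydrogenated to the phenol.
- In its favour: ring A can carry the C5 bromine from the start, so no late ring A bromination and no isopropyl/methyl differentiation is needed, which is better than the chosen plan. C8 is a methylene from the outset, so no benzhydrylic reduction is needed, also better. The ring B oxygen is fixed para to C8 by the annulation.
- Against it: the hard part of the target, a C2 carbon chain between the C1 carboxyl and the C3 oxygen, is not solved but moved into the synthesis of A5. That would probably need an ortho-halogenation and a coupling with zerovalent palladium in the presence of the C5 bromide. The enone must then be oxidised to a phenol beside a benzylic methylene. The C3' bromine must be put on a phenol with two equivalent ortho positions, with the risk of double bromination. The stereocentre of A7 is made only to be destroyed, as in the chosen plan, so the two are equal there.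
- Comparison: the key step is mild organocatalysis against a fluoride-triggered aryne cascade, and it forms two bonds as the chosen step does. Counting a six- to seven-step preparation of A5, the total would be no shorter than twelve steps.

Alternative 3: the cut is the ring A bond C1–C6, traced back to a four-membered ring. Heating cyclobutenone A8 would open it to dienylketene A9, which closes by 6π electrocyclisation and tautomerises to phenol A10.
- In its favour: the substituents on C2, C3 and C4 are placed by stepwise additions to a squaric ester, so their order is unambiguous. The key step needs no reagent. C8 is already a methylene, which is better than the chosen plan. The oxygens emerge differentiated (methyl at C3, silyl at C4), the pattern needed to direct bromine to C5, which equals the chosen plan.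
- Against it: the carbon that becomes C1 emerges bearing a hydroxyl group and not C7, so C7 must be added afterwards through the triflate and a carbonylation with zerovalent palladium next to the bulky benzyl group, before any bromine is present. Both bromines are missing, and the ring B bromination ortho to a methoxy group must compete with ring A. The squarate sequence needs several low-temperature organometallic additions, including a benzylic organometallic prone to homocoupling.
- Comparison: the chosen key step forms both C1–C7 and C2–C8, whereas this one forms neither. The total would be about thirteen to fourteen steps, longer than the chosen plan.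

Key step: step 6

## Route

Step 1
Reactants: 1 vanillin (4-hydroxy-3-methoxybenzaldehyde)
Product: 2 4-isopropoxy-3-methoxybenzaldehyde
Conditions: 2-bromopropane, K2CO3, DMF, 70 °C
Reagents that add atoms: 2-bromopropane, CC(C)Br
Why: Williamson ether synthesis; the phenoxide of 1 is alkylated by the secondary bromide in a dipolar aprotic solvent and the aldehyde is untouched.

Step 2
Reactants: 2 4-isopropoxy-3-methoxybenzaldehyde
Product: 4 4-isopropoxy-3-methoxyphenol, via aryl formate 3 (not isolated)
Conditions: mCPBA, CH2Cl2, rt; then K2CO3, MeOH, rt
Reagents that add atoms: 3-chloroperoxybenzoic acid (mCPBA), OOC(=O)c1cccc(Cl)c1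
Why: Baeyer–Villiger (Dakin-type) oxidation; the electron-rich aryl group migrates in preference to hydride to give formate 3, which mild methanolysis cleaves to the phenol.

Step 3
Reactants: 4 4-isopropoxy-3-methoxyphenol
Product: 5 4-isopropoxy-3-methoxyphenyl N-isopropylcarbamate
Conditions: i-PrNCO, Et3N (cat.), CH2Cl2, rt
Reagents that add atoms: isopropyl isocyanate, CC(C)N=C=O
Why: Base-catalysed addition of a phenol to an isocyanate (carbamoylation); the secondary carbamate is chosen because it directs lithiation and is later removed under mild amine base.

Step 4
Reactants: 5 4-isopropoxy-3-methoxyphenyl N-isopropylcarbamate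
Product: 8 4-isopropoxy-3-methoxy-2-(trimethylsilyl)phenyl N-isopropylcarbamate, via N-silyl carbamate 6 (not isolated), via N-silyl C-silyl carbamate 7 (not isolated)
Conditions: TBSOTf, TMEDA, Et2O, 0 °C → rt; n-BuLi, TMEDA, −78 °C; TMSCl, −78 °C → rt; aq. NaHSO4
Reagents that add atoms: chlorotrimethylsilane, C[Si](C)(C)Cl
Why: Directed ortho metalation of an aryl O-carbamate after N-silylation in the flask; C2–H lies between the carbamate and the C3 methoxy group and is removed in preference to C6–H, and −78 °C suppresses the anionic Fries shift. The aryllithium is silylated and the N–Si bond is hydrolysed on acidic work-up.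

Step 5
Reactants: 8 4-isopropoxy-3-methoxy-2-(trimethylsilyl)phenyl N-isopropylcarbamate
Product: 10 4-isopropoxy-3-methoxy-2-(trimethylsilyl)phenyl trifluoromethanesulfonate, via silylphenol 9 (not isolated)
Conditions: DBU, Et2NH, MeCN, 40 °C; then PhNTf2, rt
Reagents that add atoms: N-phenylbis(trifluoromethanesulfonimide), O=S(=O)(N(c1ccccc1)S(=O)(=O)C(F)(F)F)C(F)(F)F
Why: E1cB cleavage of the secondary carbamate (isopropyl isocyanate is expelled and trapped by Et2NH as a urea) followed by O-sulfonylation of the phenoxide; neither acid nor fluoride is present, so the C2–Si bond should survive.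

Step 6
Reactants: 10 4-isopropoxy-3-methoxy-2-(trimethylsilyl)phenyl trifluoromethanesulfonate; 11 tert-butyl isocyanide; 12 3-bromo-4-methoxybenzaldehyde
Product: 14 N-tert-butyl-3-(3-bromo-4-methoxyphenyl)-5-isopropoxy-4-methoxy-3H-isobenzofuran-1-imine (racemic), via aryne 13 (not isolated)
Conditions: KF, 18-crown-6, THF, 0 °C → rt (11 and 12 in excess)
Reagents that add atoms: none
Why: Aryne–isocyanide–aldehyde three-component coupling, the known route to benzo-annulated iminofurans. Fluoride attacks silicon of 10 and the resulting aryl anion expels triflate to give aryne 13 across C1–C2. The C3 methoxy group withdraws electron density through the σ framework and distorts the aryne so that C1 is the more electrophilic and less hindered terminus; the isocyanide carbon of 11 therefore adds at C1 (bond C1–C7) and the aryl anion develops at C2, stabilised by the adjacent C–O bond. This anion adds to the carbonyl of 12 (bond C2–C8), and the alkoxide closes on the nitrilium carbon by a 5-exo-dig attack to form the five-membered imidate ring. The new stereocentre at C8 arises from unbiased attack on either face of the aldehyde, so 14 is racemic; no control is needed because step 8 removes this centre. The selectivity that matters is the regiochemistry of addition to the aryne, secured by the C3 methoxy group, and the preference of the zwitterion for the aldehyde over a second aryne or a proton source, secured by slow aryne release at 0 °C under anhydrous conditions with 11 and 12 in excess. The aryl bromide of 12 is inert because neither a transition metal nor an organolithium reagent is present.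

Step 7
Reactants: 14 N-tert-butyl-3-(3-bromo-4-methoxyphenyl)-5-isopropoxy-4-methoxy-3H-isobenzofuran-1-imine (racemic)
Product: 15 3-(3-bromo-4-methoxyphenyl)-5-isopropoxy-4-methoxy-3H-isobenzofuran-1-one (racemic)
Conditions: 1 M HCl, THF, rt
Reagents that add atoms: water, O
Why: Acid hydrolysis of a cyclic imidate; N-protonation, addition of water at C7 and loss of tert-butylamine give the lactone, while the ethers, the aryl bromide and the C8 centre are not affected.

Step 8
Reactants: 15 3-(3-bromo-4-methoxyphenyl)-5-isopropoxy-4-methoxy-3H-isobenzofuran-1-one (racemic)
Product: 16 2-[(3-bromo-4-methoxyphenyl)methyl]-4-isopropoxy-3-methoxybenzoic acid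
Conditions: Et3SiH, CF3CO2H, rt → 50 °C
Reagents that add atoms: none
Why: Ionic hydrogenation; in CF3CO2H the lactone C8–O bond ionises to a benzhydryl cation stabilised by the para methoxy group of ring B and the ortho methoxy group on C3, and Et3SiH delivers hydride. The only stereocentre is erased, and aryl bromide and alkyl aryl ethers are inert to these metal-free conditions.

Step 9
Reactants: 16 2-[(3-bromo-4-methoxyphenyl)methyl]-4-isopropoxy-3-methoxybenzoic acid
Product: 17 2-[(3-bromo-4-methoxyphenyl)methyl]-4-hydroxy-3-methoxybenzoic acid
Conditions: BCl3, CH2Cl2, −78 → 0 °C; H2O
Reagents that add atoms: none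
Why: Lewis-acid ether cleavage; BCl3 removes the secondary isopropyl group much faster than methyl groups at or below 0 °C, and neither methoxy group is ortho to a carbonyl, so chelation-assisted demethylation is not expected.

Step 10
Reactants: 17 2-[(3-bromo-4-methoxyphenyl)methyl]-4-hydroxy-3-methoxybenzoic acid
Product: 18 5-bromo-2-[(3-bromo-4-methoxyphenyl)methyl]-4-hydroxy-3-methoxybenzoic acid
Conditions: NBS (1.0 equiv), MeCN, 0 °C, dark
Reagents that add atoms: N-bromosuccinimide, O=C1CCC(=O)N1Br
Why: Electrophilic aromatic bromination ortho to a phenol; C4–OH is the only free phenol and C5 its only open ortho position, as in 4-hydroxy-3-methoxybenzoic acids, while ring B is a less reactive bromoanisole. Polar solvent, low temperature and exclusion of light disfavour radical attack at C8.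

Step 11
Reactants: 18 5-bromo-2-[(3-bromo-4-methoxyphenyl)methyl]-4-hydroxy-3-methoxybenzoic acid
Product: 19 5-bromo-2-[(3-bromo-4-hydroxyphenyl)methyl]-3,4-dihydroxybenzoic acid
Conditions: BBr3 (excess), CH2Cl2, −78 °C → rt; ice-water
Reagents that add atoms: none
Why: BBr3 demethylation of both aryl methyl ethers by bromide attack on the boron-complexed O–CH3 groups; aryl bromides and the carboxyl group survive. Ring closure of the activated acid onto ring B is disfavoured because the ring B carbons ortho to C8 are meta to its oxygen.

Step 12
Reactants: 19 5-bromo-2-[(3-bromo-4-hydroxyphenyl)methyl]-3,4-dihydroxybenzoic acid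
Product: 20 3-bromo-6-[(3-bromo-4-hydroxyphenyl)methyl]-5-(hydroxymethyl)benzene-1,2-diol (target)
Conditions: BH3·THF (excess), THF, 0 °C → rt; MeOH, then aq. NH4Cl
Reagents that add atoms: none
Why: Borane reduction of a carboxylic acid through its acyloxyborane, chemoselective in the presence of aryl bromides; the phenols are held as aryloxyboranes that are released on work-up. Low temperature and a near-neutral work-up protect the para-hydroxybenzyl alcohol.

## Compound list

1 | vanillin (4-hydroxy-3-methoxybenzaldehyde) | COc1cc(C=O)ccc1O | starting material
2 | 4-isopropoxy-3-methoxybenzaldehyde | COc1cc(C=O)ccc1OC(C)C | intermediate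
3 | 4-isopropoxy-3-methoxyphenyl formate | COc1cc(OC=O)ccc1OC(C)C | intermediate
4 | 4-isopropoxy-3-methoxyphenol | COc1cc(O)ccc1OC(C)C | intermediate
5 | 4-isopropoxy-3-methoxyphenyl N-isopropylcarbamate | COc1cc(OC(=O)NC(C)C)ccc1OC(C)C | intermediate
6 | 4-isopropoxy-3-methoxyphenyl N-(tert-butyldimethylsilyl)-N-isopropylcarbamate | COc1cc(OC(=O)N(C(C)C)[Si](C)(C)C(C)(C)C)ccc1OC(C)C | intermediate
7 | 4-isopropoxy-3-methoxy-2-(trimethylsilyl)phenyl N-(tert-butyldimethylsilyl)-N-isopropylcarbamate | COc1c(OC(C)C)ccc(OC(=O)N(C(C)C)[Si](C)(C)C(C)(C)C)c1[Si](C)(C)C | intermediate
8 | 4-isopropoxy-3-methoxy-2-(trimethylsilyl)phenyl N-isopropylcarbamate | COc1c(OC(C)C)ccc(OC(=O)NC(C)C)c1[Si](C)(C)C | intermediate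
9 | 4-isopropoxy-3-methoxy-2-(trimethylsilyl)phenol | COc1c(OC(C)C)ccc(O)c1[Si](C)(C)C | intermediate
10 | 4-isopropoxy-3-methoxy-2-(trimethylsilyl)phenyl trifluoromethanesulfonate | C[Si](C)(C)c1c(OS(=O)(=O)C(F)(F)F)ccc(OC(C)C)c1OC | intermediate
11 | tert-butyl isocyanide | CC(C)(C)[N+]#[C-] | starting material
12 | 3-bromo-4-methoxybenzaldehyde | COc1ccc(C=O)cc1Br | starting material
13 | 4-isopropoxy-3-methoxy-1,2-didehydrobenzene (aryne) | COC1=C(OC(C)C)C=CC#C1 | intermediate
14 | N-tert-butyl-3-(3-bromo-4-methoxyphenyl)-5-isopropoxy-4-methoxy-3H-isobenzofuran-1-imine (racemic; C=N geometry not assigned) | CC(C)(C)N=C1OC(c2ccc(OC)c(Br)c2)c3c1ccc(OC(C)C)c3OC | intermediate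
15 | 3-(3-bromo-4-methoxyphenyl)-5-isopropoxy-4-methoxy-3H-isobenzofuran-1-one (racemic) | O=C1OC(c2ccc(OC)c(Br)c2)c3c1ccc(OC(C)C)c3OC | intermediate
16 | 2-[(3-bromo-4-methoxyphenyl)methyl]-4-isopropoxy-3-methoxybenzoic acid | OC(=O)c1ccc(OC(C)C)c(OC)c1Cc1ccc(OC)c(Br)c1 | intermediate
17 | 2-[(3-bromo-4-methoxyphenyl)methyl]-4-hydroxy-3-methoxybenzoic acid | OC(=O)c1ccc(O)c(OC)c1Cc1ccc(OC)c(Br)c1 | intermediate
18 | 5-bromo-2-[(3-bromo-4-methoxyphenyl)methyl]-4-hydroxy-3-methoxybenzoic acid | OC(=O)c1cc(Br)c(O)c(OC)c1Cc1ccc(OC)c(Br)c1 | intermediate
19 | 5-bromo-2-[(3-bromo-4-hydroxyphenyl)methyl]-3,4-dihydroxybenzoic acid | OC(=O)c1cc(Br)c(O)c(O)c1Cc1ccc(O)c(Br)c1 | intermediate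
20 | 3-bromo-6-[(3-bromo-4-hydroxyphenyl)methyl]-5-(hydroxymethyl)benzene-1,2-diol | OCc1cc(Br)c(O)c(O)c1Cc1ccc(O)c(Br)c1 | target

## Step count and risk

Total step count: 12. Longest linear sequence: 12 steps (1 to 20); 11 and 12 are bought and enter at step 6.

Least certain steps:

**Step 6 (key step).** The most likely failure is diversion of the zwitterion before it meets the aldehyde: capture by a second aryne or by traces of a proton source. The cause is that 12 is an electron-rich and therefore only moderately electrophilic aldehyde. Erosion of regioselectivity at the aryne is a smaller risk. The fallback sets out from 2 and comes back at 15. It forms only the C2–C8 bond, by directed ortho metalation of a benzamide, and carries C7 from the start: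
- 2 is oxidised with NaClO2/NaH2PO4/2-methyl-2-butene to 4-isopropoxy-3-methoxybenzoic acid F1.
- SOCl2 converts this into 4-isopropoxy-3-methoxybenzoyl chloride F2, and Et2NH then gives N,N-diethyl-4-isopropoxy-3-methoxybenzamide F3.
- s-BuLi/TMEDA in THF at −78 °C should lithiate C2 between the amide and the methoxy group. Addition of 12 gives 2-[(3-bromo-4-methoxyphenyl)(hydroxy)methyl]-N,N-diethyl-4-isopropoxy-3-methoxybenzamide F4 (racemic).
- TsOH in hot toluene lactonises this with loss of diethylamine to 15.

**Step 12.** The most likely failure is over-reduction at C7. The aryloxyborane para to C7 can assist loss of the new C7–O bond, and the resulting quinone methide would take up hydride to leave a methyl group. Incomplete reduction of the deactivated, electron-rich acyloxyborane is the opposite risk. The fallback sets out from 19 and comes back at 20, with the phenols masked so that neither process can operate: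
- Ac2O/pyridine, then aqueous work-up to hydrolyse the mixed anhydride, gives 3,4-diacetoxy-2-[(4-acetoxy-3-bromophenyl)methyl]-5-bromobenzoic acid F5.
- BH3·THF at 0 °C reduces the acid faster than the aryl esters to 4-{[2,3-diacetoxy-4-bromo-6-(hydroxymethyl)phenyl]methyl}-2-bromophenyl acetate F6.
- K2CO3 in MeOH at 0 °C, then neutralisation with aq. NH4Cl, removes the three acetates to give 20.

**Step 10.** The most likely failure is attack of the electrophile at the wrong place: ipso substitution at C1, para to the free phenol, with loss of CO2, or radical bromination of the doubly benzylic C8 methylene. The fallback sets out from 15 and comes back at 18. Bromination is moved to the lactone stage, where the carboxyl is tied up as an ester and C8 is not yet a methylene: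
- BCl3 in CH2Cl2 at −78 → 0 °C removes the isopropyl group of 15 to give 3-(3-bromo-4-methoxyphenyl)-5-hydroxy-4-methoxy-3H-isobenzofuran-1-one F7 (racemic).
- NBS in MeCN at 0 °C gives 6-bromo-3-(3-bromo-4-methoxyphenyl)-5-hydroxy-4-methoxy-3H-isobenzofuran-1-one F8 (racemic).
- Et3SiH in CF3CO2H opens and reduces this lactone to 18.

**Step 8.** The most likely failure is slow ionisation of the lactone C8–O bond, since the carboxyl group on ring A works against the cation, with intermolecular Friedel–Crafts alkylation of electron-rich rings by the cation as a competing process. The fallback sets out from 15 and comes back at 16 without any new compound. It is an electron-transfer reduction with Zn dust in aqueous NH3 (cat. CuSO4) at reflux, which cleaves the benzylic C–O bond through the radical anion of the aromatic ester and needs no carbocation. Unactivated aryl bromides are not expected to be reduced by zinc under these conditions.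

## Further compounds

F1 | step 6 | 4-isopropoxy-3-methoxybenzoic acid | COc1cc(C(=O)O)ccc1OC(C)C
F2 | step 6 | 4-isopropoxy-3-methoxybenzoyl chloride | COc1cc(C(=O)Cl)ccc1OC(C)C
F3 | step 6 | N,N-diethyl-4-isopropoxy-3-methoxybenzamide | CCN(CC)C(=O)c1ccc(OC(C)C)c(OC)c1
F4 | step 6 | 2-[(3-bromo-4-methoxyphenyl)(hydroxy)methyl]-N,N-diethyl-4-isopropoxy-3-methoxybenzamide (racemic) | CCN(CC)C(=O)c1ccc(OC(C)C)c(OC)c1C(O)c1ccc(OC)c(Br)c1
F5 | step 12 | 3,4-diacetoxy-2-[(4-acetoxy-3-bromophenyl)methyl]-5-bromobenzoic acid | CC(=O)Oc1ccc(Cc2c(C(=O)O)cc(Br)c(OC(C)=O)c2OC(C)=O)cc1Br
F6 | step 12 | 4-{[2,3-diacetoxy-4-bromo-6-(hydroxymethyl)phenyl]methyl}-2-bromophenyl acetate | CC(=O)Oc1ccc(Cc2c(CO)cc(Br)c(OC(C)=O)c2OC(C)=O)cc1Br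
F7 | step 10 | 3-(3-bromo-4-methoxyphenyl)-5-hydroxy-4-methoxy-3H-isobenzofuran-1-one (racemic) | O=C1OC(c2ccc(OC)c(Br)c2)c2c1ccc(O)c2OC
F8 | step 10 | 6-bromo-3-(3-bromo-4-methoxyphenyl)-5-hydroxy-4-methoxy-3H-isobenzofuran-1-one (racemic) | O=C1OC(c2ccc(OC)c(Br)c2)c2c1cc(Br)c(O)c2OC
F0 | step 8 | none | none
A1 | alternative 1 | 4-(benzyloxy)-1-(4-methoxyphenyl)butane-1,3-dione | COc1ccc(cc1)C(=O)CC(=O)COCc1ccccc1
A2 | alternative 1 | 4-(benzyloxy)-1-(4-methoxyphenyl)-1,3-bis(trimethylsilyloxy)buta-1,3-diene (double-bond geometry not defined) | COc1ccc(cc1)C(O[Si](C)(C)C)=CC(O[Si](C)(C)C)=COCc1ccccc1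
A3 | alternative 1 | methyl (E)-4-ethoxy-2-oxobut-3-enoate | CCO/C=C/C(=O)C(=O)OC
A4 | alternative 1 | methyl 4-(benzyloxy)-3-hydroxy-2-(4-methoxybenzoyl)benzoate | COC(=O)c1ccc(OCc2ccccc2)c(O)c1C(=O)c1ccc(OC)cc1
A5 | alternative 2 | methyl 5-bromo-3,4-dimethoxy-2-(3-oxopropyl)benzoate | COC(=O)c1cc(Br)c(OC)c(OC)c1CCC=O
A6 | alternative 2 | methyl vinyl ketone (but-3-en-2-one) | CC(=O)C=C
A7 | alternative 2 | methyl 5-bromo-3,4-dimethoxy-2-[(4-oxocyclohex-2-en-1-yl)methyl]benzoate (racemic) | COC(=O)c1cc(Br)c(OC)c(OC)c1CC1C=CC(=O)CC1
A8 | alternative 3 | 4-(tert-butyldimethylsilyloxy)-3-methoxy-2-(4-methoxybenzyl)-4-vinylcyclobut-2-enone (racemic) | C=CC1(O[Si](C)(C)C(C)(C)C)C(OC)=C(Cc2ccc(OC)cc2)C1=O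
A9 | alternative 3 | (3Z)-4-(tert-butyldimethylsilyloxy)-3-methoxy-2-(4-methoxybenzyl)hexa-1,3,5-trien-1-one (dienylketene) | O=C=C(Cc1ccc(OC)cc1)/C(OC)=C(/O[Si](C)(C)C(C)(C)C)C=C
A10 | alternative 3 | 4-(tert-butyldimethylsilyloxy)-3-methoxy-2-(4-methoxybenzyl)phenol | Oc1ccc(O[Si](C)(C)C(C)(C)C)c(OC)c1Cc1ccc(OC)cc1
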